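**Plan**

1. Retrosynthesis: the allyl-protected acid, the 6-acetate and the side-chain bonds C13=C14 and C11–C12 are cut first. This leads back to a ring-B diene with a C9 formyl group, a C5=C6 silyl enol ether and the 7α-isovalerate already in place.
2. Ring B (C5–C10) is then cut at C7–C8 and C9–C10. With C6 at the enol level, ring B is a cyclohexa-1,4-diene (C5=C6–O and C8=C9) flanked by the vicinal C6/C7 oxygens. That is the retron of a Diels–Alder reaction between but-2-ynal (C8, C9, C17, C11) and a 1-acyloxy-2-siloxy diene C10=C5–C6=C7 built on ring A.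
3. Forward: ring A is bought as β-cyclocitral. C7 is added, oxidised, brominated and esterified with isovaleric acid, and Z-selective enol silylation gives the diene. Ring B is closed last by an enantioselective [4+2], the chain is grown from C11 to C15, and C6 is adjusted at the end.
4. Stereochemistry: C10 and C7 are set together in the cycloaddition (absolute sense from the chiral oxazaborolidinium catalyst, relative 7α-O/10β-Me from the Z enol-ester geometry). C5 comes from axial protonation of the C5=C6 enol ether, C6 from α-face hydride delivery to the 6-ketone, and 13E from the olefination.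

Key step: step 7

Remark on numbering: labdane numbering is used throughout (ring A C1–C5/C10, ring B C5–C10, C17 = methyl on C8, C20 = methyl on C10, chain C11–C16).
The catalyst enantiomer for step 7 is chosen to deliver the (7S,10S) product; its sense of induction with an ynal is assigned on the first run, and both enantiomers of the catalyst are equally available.

**Step 1**
Reactants: 1 β-cyclocitral (2,6,6-trimethylcyclohex-1-ene-1-carbaldehyde)
Product: 2 1-(2,6,6-trimethylcyclohex-1-en-1-yl)ethan-1-ol (racemic)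
Conditions: MeMgBr, THF, 0 °C; sat. aq. NH4Cl
Reagents that add atoms: methylmagnesium bromide, C[Mg]Br
Why: Grignard 1,2-addition to a non-enolisable enal whose β-carbon is fully substituted, so conjugate addition should not compete; the new carbinol centre is racemic and is erased in step 2.

**Step 2**
Reactants: 2 1-(2,6,6-trimethylcyclohex-1-en-1-yl)ethan-1-ol
Product: 3 1-(2,6,6-trimethylcyclohex-1-en-1-yl)ethan-1-one
Conditions: Dess–Martin periodinane, CH2Cl2, 0 °C to rt
Reagents that add atoms: none
Why: Dess–Martin oxidation of a hindered secondary allylic alcohol under near-neutral conditions should leave the tetrasubstituted alkene untouched.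

**Step 3**
Reactants: 3 1-(2,6,6-trimethylcyclohex-1-en-1-yl)ethan-1-one
Product: 5 2-bromo-1-(2,6,6-trimethylcyclohex-1-en-1-yl)ethan-1-one, via trimethylsilyl enol ether 4 (not isolated)
Conditions: LiHMDS, TMSCl, THF, −78 °C; filter (pentane); NBS, THF, 0 °C
Reagents that add atoms: N-bromosuccinimide, O=C1CCC(=O)N1Br; chlorotrimethylsilane, C[Si](C)(C)Cl (its silyl group stays only in 4)
Why: kinetic enolisation can only occur at the methyl group (the other α-carbon is sp2), and the silyl enol ether is brominated at its terminal carbon (C7) by NBS; α-bromination via a silyl enol ether.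

**Step 4**
Reactants: 5 2-bromo-1-(2,6,6-trimethylcyclohex-1-en-1-yl)ethan-1-one; 6 3-methylbutanoic acid (isovaleric acid)
Product: 7 2-oxo-2-(2,6,6-trimethylcyclohex-1-en-1-yl)ethyl 3-methylbutanoate
Conditions: K2CO3, DMF, rt
Reagents that add atoms: none
Why: SN2 displacement of a primary α-keto bromide by a carboxylate (phenacyl-ester type alkylation) installs the C7 isovalerate at the outset.

**Step 5**
Reactants: 7 2-oxo-2-(2,6,6-trimethylcyclohex-1-en-1-yl)ethyl 3-methylbutanoate
Product: 8 (Z)-2-[(tert-butyldimethylsilyl)oxy]-2-(2,6,6-trimethylcyclohex-1-en-1-yl)ethenyl 3-methylbutanoate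
Conditions: TBSOTf, Et3N, CH2Cl2, −78 to 0 °C
Reagents that add atoms: tert-butyldimethylsilyl trifluoromethanesulfonate, CC(C)(C)[Si](C)(C)OS(=O)(=O)C(F)(F)F
Why: soft enolisation towards the doubly activated C7 methylene and O-silylation (R3SiOTf/Et3N enol silylation); the Z isomer (acyloxy trans to the bulky ring, cis to the siloxy group) should predominate because it avoids the cis ring/acyloxy interaction.

**Step 6**
Reactants: 9 but-2-yn-1-ol
Product: 10 but-2-ynal
Conditions: activated MnO2, CH2Cl2, rt; filter; used as a solution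
Reagents that add atoms: none
Why: MnO2 oxidation of a propargylic alcohol stops at the ynal, which is volatile and is therefore made fresh.

**Step 7**
Reactants: 8 (Z)-2-[(tert-butyldimethylsilyl)oxy]-2-(2,6,6-trimethylcyclohex-1-en-1-yl)ethenyl 3-methylbutanoate; 10 but-2-ynal
Product: 11 (7S,10S)-6-[(tert-butyldimethylsilyl)oxy]-11-oxodrima-5,8-dien-7α-yl 3-methylbutanoate (ring B: C5=C6–OTBS, 7α-isovalerate, C8(Me)=C9–CHO, 10β-Me)
Conditions: o-tolyl-CBS oxazaborolidine·HNTf2 (20 mol %, enantiomer chosen for 11), CH2Cl2, −78 to −40 °C; Et3N quench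
Reagents that add atoms: none
Why: Proposed new method: the chiral oxazaborolidinium ion binds the formyl group of 10 and lowers the LUMO of the conjugated triple bond, which adds across C7 and C10 of the s-cis diene in a concerted, asynchronous [4+2] cycloaddition with the C7–C8 bond leading. The closest known reaction types are chiral-Lewis-acid-catalysed Diels–Alder reactions of acetylenic aldehydes and of 2-siloxydienes, and the thermal alkyne Diels–Alder reactions of 1,3,3-trimethyl-2-vinylcyclohexene-type dienes; the catalytic enantioselective version on a diene with a fully substituted terminus and a 1-acyloxy-2-siloxy pattern has not been shown. Ring B (C5–C10) is closed by intermolecular [4+2] annulation onto the existing ring A, forming C7–C8 and C9–C10 and leaving the C8=C9 and C5=C6 double bonds. C10 and C7 form in one suprafacial event, so their relative configuration (7-H cis to the 10-methyl, hence 7α-ester/10β-methyl) follows from the Z geometry of 8 (acyloxy "outside", ring methyl "inside"), and the absolute configuration follows from the diene face that the catalyst-bound ynal can reach. The step needs regioselectivity (methyl-bearing alkyne carbon to C7, formyl-bearing carbon to C10); the 2-siloxy group and the two alkyl groups on C10 make C7 the nucleophilic terminus, and C7 is also the less hindered end. The alkyne has no endo/exo issue, and the TBS group is chosen to resist silyl transfer to the aldehyde.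

**Step 8**
Reactants: 11 (7S,10S)-6-[(tert-butyldimethylsilyl)oxy]-11-oxodrima-5,8-dien-7α-yl 3-methylbutanoate; 12 dimethyl (2-oxopropyl)phosphonate
Product: 13 (7S,10R,11E)-6-[(tert-butyldimethylsilyl)oxy]-13-oxo-14,15-dinorlabda-5,8,11-trien-7α-yl 3-methylbutanoate
Conditions: LiCl, i-Pr2NEt, MeCN, rt
Reagents that add atoms: none
Why: Horner–Wadsworth–Emmons olefination under Masamune–Roush conditions, which are too weakly basic to deprotonate C7–H, should give the E enone; the change of CIP label at C10 is formal only.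

**Step 9**
Reactants: 13 (7S,10R,11E)-6-[(tert-butyldimethylsilyl)oxy]-13-oxo-14,15-dinorlabda-5,8,11-trien-7α-yl 3-methylbutanoate
Product: 14 (7S,10R)-6-[(tert-butyldimethylsilyl)oxy]-13-oxo-14,15-dinorlabda-5,8-dien-7α-yl 3-methylbutanoate
Conditions: [(Ph3P)CuH]6, H2O, toluene, rt
Reagents that add atoms: none
Why: copper hydride conjugate reduction delivers hydride to C11, the unhindered β-carbon, while the 1,6-position C8 is fully substituted and the tetrasubstituted alkenes, silyl enol ether and ester are inert; this parallels the β-ionone to dihydro-β-ionone reduction.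

**Step 10**
Reactants: 14 (7S,10R)-6-[(tert-butyldimethylsilyl)oxy]-13-oxo-14,15-dinorlabda-5,8-dien-7α-yl 3-methylbutanoate; 15 allyl 2-(diethoxyphosphoryl)acetate
Product: 16 allyl (7S,10R,13E)-6-[(tert-butyldimethylsilyl)oxy]-7α-(3-methylbutanoyloxy)labda-5,8,13-trien-15-oate
Conditions: NaH, THF, 0 to 50 °C (phosphonate in excess over NaH)
Reagents that add atoms: none
Why: Horner–Wadsworth–Emmons olefination of a methyl ketone places the larger CH2 chain trans to the ester, so the 13E isomer should predominate and the minor Z isomer is removed by chromatography.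

**Step 11**
Reactants: 16 allyl (7S,10R,13E)-6-[(tert-butyldimethylsilyl)oxy]-7α-(3-methylbutanoyloxy)labda-5,8,13-trien-15-oate
Product: 17 allyl (5S,7S,10S,13E)-7α-(3-methylbutanoyloxy)-6-oxolabda-8,13-dien-15-oate
Conditions: HF·pyridine, pyridine, THF, 0 °C; crude product used at once
Reagents that add atoms: none
Why: acidic protodesilylation of the silyl enol ether avoids a free enolate (no acyl shift or C7 epimerisation), and the proton should enter C5 axially from the α face, anti to the 10β-methyl, giving the trans ring fusion (5α-H).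

**Step 12**
Reactants: 17 allyl (5S,7S,10S,13E)-7α-(3-methylbutanoyloxy)-6-oxolabda-8,13-dien-15-oate
Product: 18 allyl (5S,6S,7S,10S,13E)-6β-hydroxy-7α-(3-methylbutanoyloxy)labda-8,13-dien-15-oate
Conditions: NaBH4, CeCl3·7H2O, MeOH, −40 °C
Reagents that add atoms: none
Why: Luche-type borohydride reduction; the β face of C6 is screened by the syn-axial 4β- and 10β-methyl groups, so hydride should enter from the α face and give the axial 6β-alcohol, while the enoate and both esters are not reduced.

**Step 13**
Reactants: 18 allyl (5S,6S,7S,10S,13E)-6β-hydroxy-7α-(3-methylbutanoyloxy)labda-8,13-dien-15-oate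
Product: 19 allyl (5S,6S,7S,10S,13E)-6β-acetoxy-7α-(3-methylbutanoyloxy)labda-8,13-dien-15-oate
Conditions: Ac2O, DMAP, Et3N, CH2Cl2, 40 °C
Reagents that add atoms: acetic anhydride, CC(=O)OC(C)=O
Why: DMAP-catalysed acylation with excess reagent and warming is planned for the hindered axial hydroxyl, and the trans-diaxial O6/O7 arrangement should prevent acyl migration.

**Step 14**
Reactants: 19 allyl (5S,6S,7S,10S,13E)-6β-acetoxy-7α-(3-methylbutanoyloxy)labda-8,13-dien-15-oate
Product: 20 (5S,6S,7S,10S,13E)-6β-acetoxy-7α-(3-methylbutanoyloxy)labda-8,13-dien-15-oic acid (target)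
Conditions: Pd(PPh3)4 (5 mol %), morpholine, THF, rt; pH 4 work-up
Reagents that add atoms: none
Why: Pd(0)-catalysed allyl transfer to morpholine (Tsuji–Trost deallylation) cleaves the unhindered allyl ester far faster than the secondary allylic C7 ester on a tetrasubstituted alkene, and leaves acetate and isovalerate intact.

**Compound list**

1 | β-cyclocitral (2,6,6-trimethylcyclohex-1-ene-1-carbaldehyde) | CC1=C(C=O)C(C)(C)CCC1 | starting material
2 | 1-(2,6,6-trimethylcyclohex-1-en-1-yl)ethan-1-ol (racemic) | CC1=C(C(C)O)C(C)(C)CCC1 | intermediate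
3 | 1-(2,6,6-trimethylcyclohex-1-en-1-yl)ethan-1-one | CC1=C(C(C)=O)C(C)(C)CCC1 | intermediate
4 | trimethyl{[1-(2,6,6-trimethylcyclohex-1-en-1-yl)ethenyl]oxy}silane | CC1=C(C(=C)O[Si](C)(C)C)C(C)(C)CCC1 | intermediate (not isolated)
5 | 2-bromo-1-(2,6,6-trimethylcyclohex-1-en-1-yl)ethan-1-one | CC1=C(C(=O)CBr)C(C)(C)CCC1 | intermediate
6 | 3-methylbutanoic acid (isovaleric acid) | CC(C)CC(=O)O | starting material
7 | 2-oxo-2-(2,6,6-trimethylcyclohex-1-en-1-yl)ethyl 3-methylbutanoate | CC1=C(C(=O)COC(=O)CC(C)C)C(C)(C)CCC1 | intermediate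
8 | (Z)-2-[(tert-butyldimethylsilyl)oxy]-2-(2,6,6-trimethylcyclohex-1-en-1-yl)ethenyl 3-methylbutanoate | CC1=C(/C(O[Si](C)(C)C(C)(C)C)=C/OC(=O)CC(C)C)C(C)(C)CCC1 | intermediate
9 | but-2-yn-1-ol | CC#CCO | starting material
10 | but-2-ynal | CC#CC=O | intermediate
11 | (7S,10S)-6-[(tert-butyldimethylsilyl)oxy]-11-oxodrima-5,8-dien-7α-yl 3-methylbutanoate | CC(C)(C)[Si](C)(C)OC=1[C@@H](OC(=O)CC(C)C)C(C)=C(C=O)[C@@]2(C)CCCC(C)(C)C12 | intermediate
12 | dimethyl (2-oxopropyl)phosphonate | COP(=O)(CC(C)=O)OC | starting material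
13 | (7S,10R,11E)-6-[(tert-butyldimethylsilyl)oxy]-13-oxo-14,15-dinorlabda-5,8,11-trien-7α-yl 3-methylbutanoate | CC(C)(C)[Si](C)(C)OC=1[C@@H](OC(=O)CC(C)C)C(C)=C(/C=C/C(C)=O)[C@@]2(C)CCCC(C)(C)C12 | intermediate
14 | (7S,10R)-6-[(tert-butyldimethylsilyl)oxy]-13-oxo-14,15-dinorlabda-5,8-dien-7α-yl 3-methylbutanoate | CC(C)(C)[Si](C)(C)OC=1[C@@H](OC(=O)CC(C)C)C(C)=C(CCC(C)=O)[C@@]2(C)CCCC(C)(C)C12 | intermediate
15 | allyl 2-(diethoxyphosphoryl)acetate | CCOP(=O)(CC(=O)OCC=C)OCC | starting material
16 | allyl (7S,10R,13E)-6-[(tert-butyldimethylsilyl)oxy]-7α-(3-methylbutanoyloxy)labda-5,8,13-trien-15-oate | CC(C)(C)[Si](C)(C)OC=1[C@@H](OC(=O)CC(C)C)C(C)=C(CC/C(C)=C/C(=O)OCC=C)[C@@]2(C)CCCC(C)(C)C12 | intermediate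
17 | allyl (5S,7S,10S,13E)-7α-(3-methylbutanoyloxy)-6-oxolabda-8,13-dien-15-oate | O=C1[C@@H](OC(=O)CC(C)C)C(C)=C(CC/C(C)=C/C(=O)OCC=C)[C@@]2(C)CCCC(C)(C)[C@H]12 | intermediate
18 | allyl (5S,6S,7S,10S,13E)-6β-hydroxy-7α-(3-methylbutanoyloxy)labda-8,13-dien-15-oate | O[C@@H]1[C@@H](OC(=O)CC(C)C)C(C)=C(CC/C(C)=C/C(=O)OCC=C)[C@@]2(C)CCCC(C)(C)[C@H]12 | intermediate
19 | allyl (5S,6S,7S,10S,13E)-6β-acetoxy-7α-(3-methylbutanoyloxy)labda-8,13-dien-15-oate | CC(=O)O[C@@H]1[C@@H](OC(=O)CC(C)C)C(C)=C(CC/C(C)=C/C(=O)OCC=C)[C@@]2(C)CCCC(C)(C)[C@H]12 | intermediate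
20 | (5S,6S,7S,10S,13E)-6β-acetoxy-7α-(3-methylbutanoyloxy)labda-8,13-dien-15-oic acid | CC(=O)O[C@@H]1[C@@H](OC(=O)CC(C)C)C(C)=C(CC/C(C)=C/C(=O)O)[C@@]2(C)CCCC(C)(C)[C@H]12 | target

**Totals**

Total step count: 14. Longest linear sequence: 13 steps (steps 1–5 and 7–14, from β-cyclocitral).

**Steps most likely to fail**

Step 7 (proposed new method). The cycloaddition may stall because the twisted diene cannot reach the s-cis geometry at low temperature (the siloxy group at C6 lies against the C4 gem-dimethyl group). Silyl transfer may divert the reaction to 1,2-addition at the aldehyde or to four-membered ring closure, and facial selectivity or regioselectivity may be poor. Fallback: 8 and 10 are combined without catalyst in toluene at 90–110 °C (sealed tube, BHT, trace 2,6-lutidine), the known thermal mode for this class of ring-A dienes with activated alkynes, to give the racemic Diels–Alder adduct F1. Step 8 conditions convert it into the racemic dienone F2, which is resolved by preparative HPLC on a chiral stationary phase. The (7S,10R)-enantiomer is 13, where the route is rejoined; the unwanted (7R,10S)-dienone F3 is set aside.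

Step 8. Olefination of the aldehyde, flanked by the quaternary C10 and the C8 methyl, may be slow, so that base-induced γ-deprotonation at C7 with double-bond migration takes over. Fallback: the C11–C12 bond is made by alkylation instead. Compound 11 is reduced (NaBH4, CeCl3, MeOH, −78 °C) to the allylic alcohol F4, which is converted (CBr4, PPh3, 2,6-lutidine, CH2Cl2, 0 °C) into the allylic bromide F5. Alkylation of the sodium enolate of allyl acetoacetate (NaH, THF, 0 °C to rt) gives the β-keto ester F6, and Pd(PPh3)4/morpholine (THF, rt) removes the allyl group with loss of CO2 to give 14 directly, so that steps 8 and 9 are both bypassed.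

Step 13. Acylation of the axial 6β-hydroxyl, shielded by the syn-axial 4β- and 10β-methyl groups, may remain incomplete, and forcing conditions may begin to ionise the allylic C7 ester. Fallback: the oxygen is activated instead of the acyl donor. Compound 18 is deprotonated at −78 °C (LiHMDS, 1.0 equiv, THF) to the lithium alkoxide F7, which is quenched with acetyl chloride (−78 to 0 °C) to give 19.

**Further compounds**

F1 | step 7 | racemic Diels–Alder adduct (11 together with its enantiomer) | CC(C)(C)[Si](C)(C)OC=1[C@@H](OC(=O)CC(C)C)C(C)=C(C=O)[C@@]2(C)CCCC(C)(C)C12.CC(C)(C)[Si](C)(C)OC=1[C@H](OC(=O)CC(C)C)C(C)=C(C=O)[C@]2(C)CCCC(C)(C)C12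
F2 | step 7 | racemic dienone (13 together with its enantiomer) | CC(C)(C)[Si](C)(C)OC=1[C@@H](OC(=O)CC(C)C)C(C)=C(/C=C/C(C)=O)[C@@]2(C)CCCC(C)(C)C12.CC(C)(C)[Si](C)(C)OC=1[C@H](OC(=O)CC(C)C)C(C)=C(/C=C/C(C)=O)[C@]2(C)CCCC(C)(C)C12
F3 | step 7 | (7R,10S,11E)-dienone, enantiomer of 13 | CC(C)(C)[Si](C)(C)OC=1[C@H](OC(=O)CC(C)C)C(C)=C(/C=C/C(C)=O)[C@]2(C)CCCC(C)(C)C12
F4 | step 8 | 6-[(tert-butyldimethylsilyl)oxy]-11-hydroxydrima-5,8-dien-7α-yl 3-methylbutanoate (10β-methyl) | CC(C)(C)[Si](C)(C)OC=1[C@@H](OC(=O)CC(C)C)C(C)=C(CO)[C@@]2(C)CCCC(C)(C)C12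
F5 | step 8 | 11-bromo-6-[(tert-butyldimethylsilyl)oxy]drima-5,8-dien-7α-yl 3-methylbutanoate (10β-methyl) | CC(C)(C)[Si](C)(C)OC=1[C@@H](OC(=O)CC(C)C)C(C)=C(CBr)[C@@]2(C)CCCC(C)(C)C12
F6 | step 8 | allyl 2-acetyl-3-[6-(tert-butyldimethylsilyloxy)-7α-(3-methylbutanoyloxy)-11-nordrima-5,8-dien-9-yl]propanoate (epimers at the new chain carbon) | CC(C)(C)[Si](C)(C)OC=1[C@@H](OC(=O)CC(C)C)C(C)=C(CC(C(C)=O)C(=O)OCC=C)[C@@]2(C)CCCC(C)(C)C12
F7 | step 13 | lithium 6β-alkoxide of 18 | [Li+].[O-][C@@H]1[C@@H](OC(=O)CC(C)C)C(C)=C(CC/C(C)=C/C(=O)OCC=C)[C@@]2(C)CCCC(C)(C)[C@H]12
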